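**Retrosynthetic overview**

1. Locants used throughout: ring A = C1–C5 and C10, ring B = C5–C10; C4 carries CO2Me (C18) and a methyl, C8 a methyl, C9 a methyl and the chain C11–C15 (C16 on C13). The last three steps are only an esterification, a desilylation and a formylation.
2. Key disconnection: the C4–C5 bond, by a retro-Ireland–Claisen rearrangement. The unit C18(=O)–C4–C5–C10=C1 is a γ,δ-unsaturated acid, and C1 and C4 are 1,4-related in ring A through C2–C3. An oxygen on C1 can therefore be tied to C18 as a six-membered lactone; this C1–O bond is absent from the target and is cleaved in the ring closure itself.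
3. The lactone comes from a reagent-controlled reduction of a C1 enone. The enone is made by joining a ring B enol triflate, CO and a C2–C4/C18 alkylborane in one carbonylative coupling.
4. Ring B comes from 2-methylcyclohex-2-enone: a catalytic asymmetric methyl conjugate addition sets C8, a trans Michael alkylation relays it to C9, and the side chain is finished by olefination.
5. Ring order: ring B is bought, the temporary lactone ring is formed next, and ring A is closed last in the key step, which sets C4 and C5 from C1.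

Key step: step 9

Assumption: the enantiomer of the phosphoramidite ligand L* (BINOL-derived, bis(1-phenylethyl)amine unit) that gives the (3R) adduct in step 1 is to be assigned in a test run; C4 in compounds 16 and 19–22 is an unresolved stereocentre of no consequence, because it becomes planar in step 9.

**Step 1**
Reactants: 1 2-methylcyclohex-2-en-1-one; 2 trimethylaluminium; 3 trimethylsilyl trifluoromethanesulfonate
Product: 5 trimethyl{[(3R)-2,3-dimethylcyclohex-1-en-1-yl]oxy}silane, via dimethylaluminium enolate 4 (not isolated)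
Conditions: Me3Al, copper thiophene-2-carboxylate (2 mol %), L* (4 mol %), Et2O, −30 °C; then Me3SiOTf, −30 °C → rt
Reagents that add atoms: trimethylaluminium, C[Al](C)C; trimethylsilyl trifluoromethanesulfonate, C[Si](C)(C)OS(=O)(=O)C(F)(F)F
Why: Copper-catalysed asymmetric conjugate addition of the methyl group, with the ligand choosing the enone face, sets C8, and O-silylation of the aluminium enolate fixes the enol double bond at C9=C10.

**Step 2**
Reactants: 5 silyl enol ether; 6 but-3-en-2-one
Product: 7 (2S,3R)-2,3-dimethyl-2-(3-oxobutyl)cyclohexan-1-one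
Conditions: BF3·OEt2, i-PrOH, CH2Cl2, −78 °C
Reagents that add atoms: but-3-en-2-one, CC(=O)C=C
Why: Mukaiyama–Michael addition in which the C8 methyl sits pseudoaxial to avoid A(1,2) strain with the C9 methyl, so the enone should add to C9 from the opposite face and give the quaternary centre with the two methyls cis.

**Step 3**
Reactants: 7 diketone; 8 triethyl phosphonoacetate
Product: 9 ethyl (2E)-5-[(1S,2R)-1,2-dimethyl-6-oxocyclohexyl]-3-methylpent-2-enoate
Conditions: NaH, THF, 0 °C → 40 °C
Reagents that add atoms: triethyl phosphonoacetate, CCOC(=O)CP(=O)(OCC)OCC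
Why: Horner–Wadsworth–Emmons olefination should occur at the unhindered methyl ketone and not at the neopentyl ring ketone, and the stabilised phosphonate favours the E enoate (any Z isomer is to be removed by chromatography).

**Step 4**
Reactants: 9 keto enoate; 10 N-(5-chloropyridin-2-yl)-1,1,1-trifluoro-N-[(trifluoromethyl)sulfonyl]methanesulfonamide
Product: 12 ring B enol triflate enoate, via lithium enolate 11 (not isolated)
Conditions: LiN(SiMe3)2, THF, −78 °C; then 10, −78 → 0 °C
Reagents that add atoms: triflimide 10, O=S(=O)(N(c1ccc(Cl)cn1)S(=O)(=O)C(F)(F)F)C(F)(F)F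
Why: Kinetic enolisation with the weak hindered amide is possible only on the C5 side of the ketone (C9 is quaternary) and should be faster than γ-deprotonation of the enoate, and O-triflation of the enolate gives the C10=C5 enol triflate.

**Step 5**
Reactants: 12 enol triflate enoate
Product: 13 (5R,6S)-6-[(3E)-5-hydroxy-3-methylpent-3-en-1-yl]-5,6-dimethylcyclohex-1-en-1-yl trifluoromethanesulfonate
Conditions: i-Bu2AlH, CH2Cl2, −78 °C; aq. potassium sodium tartrate
Reagents that add atoms: none
Why: 1,2-Reduction of the conjugated ester by the aluminium hydride gives the allylic alcohol at low temperature and leaves the enol triflate and the alkene geometry untouched.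

**Step 6**
Reactants: 13 allylic alcohol; 14 tert-butylchlorodimethylsilane
Product: 15 (5R,6S)-6-{(3E)-5-[(tert-butyldimethylsilyl)oxy]-3-methylpent-3-en-1-yl}-5,6-dimethylcyclohex-1-en-1-yl trifluoromethanesulfonate
Conditions: imidazole, CH2Cl2, rt
Reagents that add atoms: tert-butylchlorodimethylsilane, CC(C)(C)[Si](C)(C)Cl
Why: Standard silylation of the primary alcohol gives an ether that tolerates the base, hydride and heat of steps 7 to 10.

**Step 7**
Reactants: 15 enol triflate; 16 methyl 2-methylbut-3-enoate; 17 9-borabicyclo[3.3.1]nonane; 18 carbon monoxide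
Product: 20 methyl 5-[(5R,6S)-6-{(3E)-5-[(tert-butyldimethylsilyl)oxy]-3-methylpent-3-en-1-yl}-5,6-dimethylcyclohex-1-en-1-yl]-2-methyl-5-oxopentanoate, via alkylborane 19 (not isolated)
Conditions: 16, 9-BBN-H, THF, 0 °C → rt; then 15, PdCl2(dppf) (5 mol %), K3PO4, CO (1 atm), THF/DMF, 50 °C
Reagents that add atoms: methyl 2-methylbut-3-enoate, C=CC(C)C(=O)OC; carbon monoxide, [C-]#[O+]
Why: Carbonylative Suzuki–Miyaura coupling in which anti-Markovnikov hydroboration of 16 gives the primary alkylborane and the alkenylpalladium from 15 inserts CO before B-alkyl transmetalation, so that triflate, CO and borane are joined as the C10–C1(=O)–C2 enone.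

**Step 8**
Reactants: 20 enone
Product: 22 (6R)-6-[(5R,6S)-6-{(3E)-5-[(tert-butyldimethylsilyl)oxy]-3-methylpent-3-en-1-yl}-5,6-dimethylcyclohex-1-en-1-yl]-3-methyloxan-2-one, via hydroxy ester 21 (not isolated)
Conditions: (S)-2-methyl-CBS-oxazaborolidine (20 mol %), catecholborane, PhMe, −78 °C; MeOH; then pyridinium p-toluenesulfonate (cat.), 4 Å MS, PhMe, 40 °C
Reagents that add atoms: none
Why: Corey–Bakshi–Shibata reduction under reagent control, in which the bulky ring B alkenyl group acts as the large substituent so that the (S)-catalyst should give the (1R)-carbinol, followed by acid-catalysed lactonisation of the δ-hydroxy ester.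

**Step 9**
Reactants: 22 lactone; 23 chlorotrimethylsilane
Product: 27 (1S,5S,6R,8aR)-5-{(3E)-5-[(tert-butyldimethylsilyl)oxy]-3-methylpent-3-en-1-yl}-1,5,6-trimethyl-1,2,3,5,6,7,8,8a-octahydronaphthalene-1-carboxylic acid, via lithium lactone enolate 24 (not isolated), via silyl ketene acetal 25 (not isolated), via trimethylsilyl ester 26 (not isolated)
Conditions: LiN(i-Pr)2, THF, −78 °C; Me3SiCl/Et3N, −78 °C → rt; PhMe, 105 °C; then H2O/THF, citric acid to pH 4
Reagents that add atoms: none
Why: Ireland–Claisen rearrangement of a lactone silyl ketene acetal: deprotonation at C4 and O-silylation give the cyclic ketene acetal 25, whose C4=C18(OSiMe3)–O–C1–C10=C5 array undergoes a concerted [3,3] shift that forms C4–C5, breaks the temporary C1–O bond and moves the alkene to C1=C10. The closest known reaction type is the carbocycle-forming ester-enolate Claisen rearrangement of 6-alkenyl-δ-lactones. Ring A (C1–C5, C10) closes in the sigmatropic shift itself, through a boat-like bicyclo[2.2.2]-type transition state; the chair is excluded because the C2–C3 tether must keep C2 syn to C5, which also makes the ring alkene Z. C5 is controlled by C1: bond formation is suprafacial, so C4 arrives on the ring B face from which the (1R)-oxygen leaves, the face syn to C11 and anti to the C9 methyl, and H5 ends trans to C11 as required. C4 is controlled by the ring-locked ketene acetal geometry (C3 cis to the ring oxygen, methyl outside) inside that boat, which places the carboxyl anti to H5 and the methyl cis to it, so both C4 epimers of 22 converge on one product. The step needs no choice between competing transition states, only clean O-silylation and survival of the silyl ether, which the low-temperature amide base, the small Me3Si group and neutral heating should secure.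

**Step 10**
Reactants: 27 acid; 28 iodomethane
Product: 29 methyl (1S,5S,6R,8aR)-5-{(3E)-5-[(tert-butyldimethylsilyl)oxy]-3-methylpent-3-en-1-yl}-1,5,6-trimethyl-1,2,3,5,6,7,8,8a-octahydronaphthalene-1-carboxylate
Conditions: K2CO3, MeI, DMF, rt
Reagents that add atoms: iodomethane, CI
Why: SN2 O-alkylation of the carboxylate by iodomethane esterifies the hindered neopentyl acid without touching the C4 stereocentre.

**Step 11**
Reactants: 29 silyl ether methyl ester
Product: 30 methyl (1S,5S,6R,8aR)-5-[(3E)-5-hydroxy-3-methylpent-3-en-1-yl]-1,5,6-trimethyl-1,2,3,5,6,7,8,8a-octahydronaphthalene-1-carboxylate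
Conditions: HF·pyridine, pyridine, THF, 0 °C → rt
Reagents that add atoms: none
Why: Fluoride-mediated desilylation cleaves the Si–O bond of the primary silyl ether under buffered conditions that leave the hindered ester and both trisubstituted alkenes intact.

**Step 12**
Reactants: 30 allylic alcohol; 31 2,2,2-trifluoroethyl formate
Product: 32 methyl (1S,5S,6R,8aR)-5-[(3E)-5-(formyloxy)-3-methylpent-3-en-1-yl]-1,5,6-trimethyl-1,2,3,5,6,7,8,8a-octahydronaphthalene-1-carboxylate (CNP0188193.1)
Conditions: 31 (excess), THF, 60 °C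
Reagents that add atoms: 2,2,2-trifluoroethyl formate, O=COCC(F)(F)F
Why: O-Formylation of the primary allylic alcohol by acyl transfer from the activated formate should proceed under neutral conditions that avoid allylic ionisation.

**Compound list**

1 | 2-methylcyclohex-2-en-1-one | CC1=CCCCC1=O | starting material
2 | trimethylaluminium | C[Al](C)C | starting material
3 | trimethylsilyl trifluoromethanesulfonate | C[Si](C)(C)OS(=O)(=O)C(F)(F)F | starting material
4 | {[(3R)-2,3-dimethylcyclohex-1-en-1-yl]oxy}dimethylalumane | C[C@@H]1CCCC(O[Al](C)C)=C1C | intermediate (not isolated)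
5 | trimethyl{[(3R)-2,3-dimethylcyclohex-1-en-1-yl]oxy}silane | C[C@@H]1CCCC(O[Si](C)(C)C)=C1C | intermediate
6 | but-3-en-2-one | CC(=O)C=C | starting material
7 | (2S,3R)-2,3-dimethyl-2-(3-oxobutyl)cyclohexan-1-one | O=C1CCC[C@@H](C)[C@]1(C)CCC(C)=O | intermediate
8 | triethyl phosphonoacetate | CCOC(=O)CP(=O)(OCC)OCC | starting material
9 | ethyl (2E)-5-[(1S,2R)-1,2-dimethyl-6-oxocyclohexyl]-3-methylpent-2-enoate | CCOC(=O)/C=C(\C)CC[C@@]1(C)[C@H](C)CCCC1=O | intermediate
10 | N-(5-chloropyridin-2-yl)-1,1,1-trifluoro-N-[(trifluoromethyl)sulfonyl]methanesulfonamide | O=S(=O)(N(c1ccc(Cl)cn1)S(=O)(=O)C(F)(F)F)C(F)(F)F | starting material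
11 | lithium (5R,6S)-6-[(3E)-5-ethoxy-3-methyl-5-oxopent-3-en-1-yl]-5,6-dimethylcyclohex-1-en-1-olate | CCOC(=O)/C=C(\C)CC[C@@]1(C)[C@H](C)CCC=C1O[Li] | intermediate (not isolated)
12 | (5R,6S)-6-[(3E)-5-ethoxy-3-methyl-5-oxopent-3-en-1-yl]-5,6-dimethylcyclohex-1-en-1-yl trifluoromethanesulfonate | CCOC(=O)/C=C(\C)CC[C@@]1(C)[C@H](C)CCC=C1OS(=O)(=O)C(F)(F)F | intermediate
13 | (5R,6S)-6-[(3E)-5-hydroxy-3-methylpent-3-en-1-yl]-5,6-dimethylcyclohex-1-en-1-yl trifluoromethanesulfonate | OC/C=C(\C)CC[C@@]1(C)[C@H](C)CCC=C1OS(=O)(=O)C(F)(F)F | intermediate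
14 | tert-butylchlorodimethylsilane | CC(C)(C)[Si](C)(C)Cl | starting material
15 | (5R,6S)-6-{(3E)-5-[(tert-butyldimethylsilyl)oxy]-3-methylpent-3-en-1-yl}-5,6-dimethylcyclohex-1-en-1-yl trifluoromethanesulfonate | CC(C)(C)[Si](C)(C)OC/C=C(\C)CC[C@@]1(C)[C@H](C)CCC=C1OS(=O)(=O)C(F)(F)F | intermediate
16 | methyl 2-methylbut-3-enoate (racemic) | C=CC(C)C(=O)OC | starting material
17 | 9-borabicyclo[3.3.1]nonane | [H]B1C2CCCC1CCC2 | starting material
18 | carbon monoxide | [C-]#[O+] | starting material
19 | methyl 4-(9-borabicyclo[3.3.1]nonan-9-yl)-2-methylbutanoate | COC(=O)C(C)CCB1C2CCCC1CCC2 | intermediate (not isolated)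
20 | methyl 5-[(5R,6S)-6-{(3E)-5-[(tert-butyldimethylsilyl)oxy]-3-methylpent-3-en-1-yl}-5,6-dimethylcyclohex-1-en-1-yl]-2-methyl-5-oxopentanoate (C2 epimers) | COC(=O)C(C)CCC(=O)C1=CCC[C@@H](C)[C@]1(C)CC/C(C)=C/CO[Si](C)(C)C(C)(C)C | intermediate
21 | methyl (5R)-5-[(5R,6S)-6-{(3E)-5-[(tert-butyldimethylsilyl)oxy]-3-methylpent-3-en-1-yl}-5,6-dimethylcyclohex-1-en-1-yl]-5-hydroxy-2-methylpentanoate (C2 epimers) | COC(=O)C(C)CC[C@@H](O)C1=CCC[C@@H](C)[C@]1(C)CC/C(C)=C/CO[Si](C)(C)C(C)(C)C | intermediate (not isolated)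
22 | (6R)-6-[(5R,6S)-6-{(3E)-5-[(tert-butyldimethylsilyl)oxy]-3-methylpent-3-en-1-yl}-5,6-dimethylcyclohex-1-en-1-yl]-3-methyloxan-2-one (C3 epimers) | CC1CC[C@@H](OC1=O)C1=CCC[C@@H](C)[C@]1(C)CC/C(C)=C/CO[Si](C)(C)C(C)(C)C | intermediate
23 | chlorotrimethylsilane | C[Si](C)(C)Cl | starting material
24 | lithium (6R)-6-[(5R,6S)-6-{(3E)-5-[(tert-butyldimethylsilyl)oxy]-3-methylpent-3-en-1-yl}-5,6-dimethylcyclohex-1-en-1-yl]-3-methyl-5,6-dihydro-4H-pyran-2-olate | CC1=C(O[Li])O[C@H](CC1)C1=CCC[C@@H](C)[C@]1(C)CC/C(C)=C/CO[Si](C)(C)C(C)(C)C | intermediate (not isolated)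
25 | {[(2R)-2-[(5R,6S)-6-{(3E)-5-[(tert-butyldimethylsilyl)oxy]-3-methylpent-3-en-1-yl}-5,6-dimethylcyclohex-1-en-1-yl]-5-methyl-3,4-dihydro-2H-pyran-6-yl]oxy}trimethylsilane | CC1=C(O[Si](C)(C)C)O[C@H](CC1)C1=CCC[C@@H](C)[C@]1(C)CC/C(C)=C/CO[Si](C)(C)C(C)(C)C | intermediate (not isolated)
26 | trimethylsilyl (1S,5S,6R,8aR)-5-{(3E)-5-[(tert-butyldimethylsilyl)oxy]-3-methylpent-3-en-1-yl}-1,5,6-trimethyl-1,2,3,5,6,7,8,8a-octahydronaphthalene-1-carboxylate | C[Si](C)(C)OC(=O)[C@@]1(C)CCC=C2[C@H]1CC[C@@H](C)[C@]2(C)CC/C(C)=C/CO[Si](C)(C)C(C)(C)C | intermediate (not isolated)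
27 | (1S,5S,6R,8aR)-5-{(3E)-5-[(tert-butyldimethylsilyl)oxy]-3-methylpent-3-en-1-yl}-1,5,6-trimethyl-1,2,3,5,6,7,8,8a-octahydronaphthalene-1-carboxylic acid | OC(=O)[C@@]1(C)CCC=C2[C@H]1CC[C@@H](C)[C@]2(C)CC/C(C)=C/CO[Si](C)(C)C(C)(C)C | intermediate
28 | iodomethane | CI | starting material
29 | methyl (1S,5S,6R,8aR)-5-{(3E)-5-[(tert-butyldimethylsilyl)oxy]-3-methylpent-3-en-1-yl}-1,5,6-trimethyl-1,2,3,5,6,7,8,8a-octahydronaphthalene-1-carboxylate | COC(=O)[C@@]1(C)CCC=C2[C@H]1CC[C@@H](C)[C@]2(C)CC/C(C)=C/CO[Si](C)(C)C(C)(C)C | intermediate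
30 | methyl (1S,5S,6R,8aR)-5-[(3E)-5-hydroxy-3-methylpent-3-en-1-yl]-1,5,6-trimethyl-1,2,3,5,6,7,8,8a-octahydronaphthalene-1-carboxylate | COC(=O)[C@@]1(C)CCC=C2[C@H]1CC[C@@H](C)[C@]2(C)CC/C(C)=C/CO | intermediate
31 | 2,2,2-trifluoroethyl formate | O=COCC(F)(F)F | starting material
32 | methyl (1S,5S,6R,8aR)-5-[(3E)-5-(formyloxy)-3-methylpent-3-en-1-yl]-1,5,6-trimethyl-1,2,3,5,6,7,8,8a-octahydronaphthalene-1-carboxylate | COC(=O)[C@@]1(C)CCC=C2[C@H]1CC[C@@H](C)[C@]2(C)CC/C(C)=C/COC=O | target

**Totals**

Total step count: 12. Longest linear sequence: 12 steps (from 1; the alkylborane 19 is made in the flask of step 7).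

**Steps most likely to fail**

Step 9. The boat-like transition state is compressed between the silyloxy group of the ketene acetal and the C9 substituents of ring B, so the rearrangement may be slower than loss of the ketene acetal by hydrolysis, C-silylation or ionisation of the allylic C–O bond. The fallback sets out from enol triflate 15. Stille coupling with Bu3SnCH=CH2 (Pd(PPh3)4, LiCl, THF, reflux) would give the ring B vinyl diene tert-butyl({(2E)-5-[(1S,6R)-2-ethenyl-1,6-dimethylcyclohex-2-en-1-yl]-3-methylpent-2-en-1-yl}oxy)dimethylsilane F1. A Diels–Alder reaction of F1 with methyl methacrylate (MeAlCl2, CH2Cl2, low temperature, or neat at high temperature) would then build ring A by forming C4–C5 and C2–C3 together, with the ester endo and the dienophile anti to the pseudoaxial C9 methyl. Regio- and stereoisomers would have to be separated, and the route is rejoined at methyl ester 29.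

Step 7. At the hindered alkenylpalladium, direct B-alkyl coupling without CO, or β-hydride loss from the alkyl partner, may outrun CO insertion and acyl transfer. The fallback sets out from enol triflate 15. Carbonylative Stille coupling with Bu3SnCH=CH2 (Pd(PPh3)4, LiCl, CO, THF) would give the cross-conjugated divinyl ketone 1-[(5R,6S)-6-{(3E)-5-[(tert-butyldimethylsilyl)oxy]-3-methylpent-3-en-1-yl}-5,6-dimethylcyclohex-1-en-1-yl]prop-2-en-1-one F2. Uncatalysed Mukaiyama–Michael addition of commercial 1-methoxy-1-(trimethylsilyloxy)prop-1-ene in warm MeCN (no Lewis acid, to avoid Nazarov cyclisation) would add C4 to the unsubstituted vinyl terminus and give the silyl enol ether methyl 5-[(5R,6S)-6-{(3E)-5-[(tert-butyldimethylsilyl)oxy]-3-methylpent-3-en-1-yl}-5,6-dimethylcyclohex-1-en-1-yl]-2-methyl-5-[(trimethylsilyl)oxy]pent-4-enoate F3. Mildly acidic work-up hydrolyses F3 to enone 20, where the route is rejoined.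

Step 3. Olefination of the methyl ketone may give poor E/Z control, and the 1,5-diketone may cyclise by aldol reaction under the basic conditions. The fallback sets out from silyl enol ether 5 and fixes the alkene geometry by syn carbometalation of an alkyne. Mukaiyama–Michael addition to acrolein (conditions of step 2) would give the keto aldehyde 3-[(1S,2R)-1,2-dimethyl-6-oxocyclohexyl]propanal F4. Seyferth–Gilbert homologation with dimethyl (1-diazo-2-oxopropyl)phosphonate (K2CO3, MeOH) would give the alkynyl ketone (2S,3R)-2-(but-3-yn-1-yl)-2,3-dimethylcyclohexan-1-one F5. LiN(SiMe3)2 and triflimide 10 would give the alkynyl enol triflate (5R,6S)-6-(but-3-yn-1-yl)-5,6-dimethylcyclohex-1-en-1-yl trifluoromethanesulfonate F6. Zirconium-catalysed methylalumination (Me3Al, Cp2ZrCl2, CH2Cl2) followed by ClCO2Et would give enoate 12 as the E isomer, where the route is rejoined.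

**Further compounds**

F1 | step 9 | tert-butyl({(2E)-5-[(1S,6R)-2-ethenyl-1,6-dimethylcyclohex-2-en-1-yl]-3-methylpent-2-en-1-yl}oxy)dimethylsilane | C=CC1=CCC[C@@H](C)[C@]1(C)CC/C(C)=C/CO[Si](C)(C)C(C)(C)C
F2 | step 7 | 1-[(5R,6S)-6-{(3E)-5-[(tert-butyldimethylsilyl)oxy]-3-methylpent-3-en-1-yl}-5,6-dimethylcyclohex-1-en-1-yl]prop-2-en-1-one | C=CC(=O)C1=CCC[C@@H](C)[C@]1(C)CC/C(C)=C/CO[Si](C)(C)C(C)(C)C
F3 | step 7 | methyl 5-[(5R,6S)-6-{(3E)-5-[(tert-butyldimethylsilyl)oxy]-3-methylpent-3-en-1-yl}-5,6-dimethylcyclohex-1-en-1-yl]-2-methyl-5-[(trimethylsilyl)oxy]pent-4-enoate | COC(=O)C(C)CC=C(O[Si](C)(C)C)C1=CCC[C@@H](C)[C@]1(C)CC/C(C)=C/CO[Si](C)(C)C(C)(C)C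
F4 | step 3 | 3-[(1S,2R)-1,2-dimethyl-6-oxocyclohexyl]propanal | O=CCC[C@@]1(C)[C@H](C)CCCC1=O
F5 | step 3 | (2S,3R)-2-(but-3-yn-1-yl)-2,3-dimethylcyclohexan-1-one | C#CCC[C@@]1(C)[C@H](C)CCCC1=O
F6 | step 3 | (5R,6S)-6-(but-3-yn-1-yl)-5,6-dimethylcyclohex-1-en-1-yl trifluoromethanesulfonate | C#CCC[C@@]1(C)[C@H](C)CCC=C1OS(=O)(=O)C(F)(F)F
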